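The midnight flask is slow: between 14 min and 59 min its product grows at 0.00424 M min⁻¹. Dividing this slope by the free catalyst charged gives 0.0849 min⁻¹. This is the turnover rate, steady product per charged free catalyst.

| flask | starting material | partner | free catalyst | product | time |
|---|---|---|---|---|---|
| midnight | 0.500 M | 1.50 M | 0.0500 M |  |  |
| winter | 0.500 M | 3.00 M | 0.0500 M |  |  |
| noon | 0.500 M | 1.50 M | 0.0750 M |  |  |
| dusk | 0.500 M | 1.50 M | 0.0500 M | 0.150 M |  |
| dawn | 0.170 M | 1.50 M | 0.0250 M |  | 59 min |

| run | time / min | [product] / M |
|---|---|---|
| midnight run | 4.5 | 0.008 |
| midnight run | 14 | 0.065 |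
| midnight run | 26 | 0.120 |
| midnight run | 41 | 0.182 |
| midnight run | 59 | 0.256 |
| winter run | 4.5 | 0.015 |
| winter run | 14 | 0.062 |
| winter run | 26 | 0.125 |
| winter run | 41 | 0.193 |
| winter run | 59 | 0.260 |
| noon run | 4.5 | 0.020 |
| noon run | 14 | 0.089 |
| noon run | 26 | 0.176 |
| noon run | 41 | 0.264 |
| noon run | 59 | 0.360 |
| dusk run | 4.5 | 0.161 |
| dusk run | 14 | 0.210 |
| dusk run | 26 | 0.276 |
| dusk run | 41 | 0.336 |
| dusk run | 59 | 0.407 |

(scatter of a reading: 0.003 M)

- Overall: starting material + partner -> product, with free catalyst as catalyst.
- Constant volume, constant temperature.
- The analysis sees a species whether free or bound.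
- An order is taken over about fifteen percent of the charge, up and down.

1. reaction order in [partner] at the outset, round the charge of the midnight run, defined at two percent of the starting material turned into product
2. reaction order in [free catalyst] at the outset, round the charge of the midnight run, defined at two percent of the starting material turned into product
3. product in the dawn run at 59 min, as a share of the starting material charged

Partner comes first. If the slope followed [partner] in proportion, winter, with 3.00 M against 1.50 M, would climb at twice the midnight slope. Winter's slope is 0.00440 M min⁻¹, about the same as midnight's, so the partner order reads 0.0519.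

Catalyst comes next. With every catalyst turning at the same rate, noon's charge would raise the slope by a factor 1.50. Noon climbs at 0.00602 M min⁻¹, a factor 1.42, so the catalyst order reads 0.863.

Added product could hold catalyst back. Dusk starts with 0.150 M and climbs at 0.00438 M min⁻¹, about the same as midnight.

Both orders are steady-stretch readings, carried to the outset with reserve. Midnight's 0.008 M at 4.5 min lies below the 0.0191 M that the steady slope gives, so the rate is still building there.

Dawn lowers two settings: [free catalyst] to 0.0250 M and [starting material] to 0.170 M. That charge is less than the 0.244 M midnight still holds at 59 min. Noon ends below it, with 0.140 M unturned at 59 min, but that is one last stretch of its readings, so dawn is solved at both ends.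

If the rate ignores what is left, the turnover rate gives 73.7% at 59 min. If the rate is proportional to what is left (pseudo-first-order), scaled to midnight's mean 0.340 M over the stretch, it gives 30.8%. The midpoint, 52.2%, is the reckoning committed to.

The forecast gives 0.3 (0.08 to 0.5) and 0.62 (0.45 to 0.95) for the orders, placing two percent conversion inside the lag, and 38% (30% to 46%) for dawn, on the ground that "The rate falls gently with substrate".

    free catalyst + starting material → catalyst-substrate complex (4.212 M⁻¹ min⁻¹)
    catalyst-substrate complex + partner → loaded catalyst (1.092 M⁻¹ min⁻¹)
    loaded catalyst → product + free catalyst (0.2124 min⁻¹)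
    2 starting material ⇌ idle substrate dimer, settled at all times (49.20 M⁻¹)
    free catalyst → spent catalyst (0.01140 min⁻¹)

The flask gives 0.063 for partner against the reckoned 0.0519, and 0.75 for catalyst against the reckoned 0.863. Dawn gives 51.4% against the reckoned 52.2%. In these steps starting material pairs into idle substrate dimer with 49.2 M⁻¹. Dawn's product, 0.0873 M, is a mean 0.0592 min⁻¹ per charged free catalyst, against the turnover rate of 0.0849 min⁻¹. At the turnover rate, noon needs 39.3 min to make half of its starting material charged, and noon reaches that point at 38.4 min.

The numbers in the tables stem from a simulated flask with made-up constants, and the scatter is random.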